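**Plan**

1. Ring numbering used throughout: C1 (C=O), C2 (allyl), C3, C4 (quaternary; OMe and side chain), C5 (OMe), C6; Cα is the side-chain carbon on C4.
2. Retrosynthesis: cut C2–allyl (cross-coupling at a C2 enol triflate), take the C2 oxygen back to a C2 methylene, cut Cα=Cβ of the styrene (olefination of a C4 acetyl group), then cut the ring bonds C2–C3 and C4–C5 ([4+2]).
3. Enabling feature: the C5(OMe)=C6–C1(=O) unit is what a 1,1-dimethoxy-3-silyloxybutadiene leaves after loss of silyl and one methanol, and C4 with its methoxy group and an acetyl precursor of Cα is the α-carbon of an α-methoxy vinyl ketone; C1, C2, C5, C6 come from the diene, C3 and C4 from the enone.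
4. Forward: the cycloaddition closes the only new ring; the purchased aryl ring is joined by olefination; C2 is then oxidised to the diosphenol, triflated and allylated.
5. Stereochemistry: the single stereocentre C4 is set in the cycloaddition by a chiral copper bis(oxazoline) chelate and, being quaternary, cannot epimerise later; the E olefin comes from the Horner–Wadsworth–Emmons step.
6. The C2=C3 double bond is fixed by enolisation of a 1,2-dione, not by an elimination next to the allyl group, whose direction would be uncertain.

Key step: step 6

Assumption: the sense of induction of a copper bis(oxazoline) chelate with this dienophile cannot be taken from a close precedent, so the tert-butyl ligand, tBu-box = 2,2'-(propane-2,2-diyl)bis(4-tert-butyl-4,5-dihydro-1,3-oxazole), is to be used as the enantiomer that delivers the R ketone.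

Step 1
Reactants: 1 3,3-dimethoxybutan-2-one
Product: 2 3-methoxybut-3-en-2-one
Conditions: TsOH·H2O (cat.), hydroquinone (trace), neat, 140–150 °C, MeOH distilled off; fractional distillation
Reagents that add atoms: none
Why: Acid-catalysed loss of methanol from the α-keto ketal (oxocarbenium ion, then deprotonation of the adjacent methyl group) gives the captodative enol ether, and removal of methanol drives the equilibrium in this established ketal-to-enol-ether elimination.

Step 2
Reactants: 3 acetyl chloride; 4 1,1-dichloroethene
Product: 6 4,4-dichlorobut-3-en-2-one, via 4,4,4-trichlorobutan-2-one 5 (not isolated)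
Conditions: AlCl3 (1.1 equiv), CH2Cl2, 0 °C → rt; ice/aq HCl quench; distillation under reduced pressure
Reagents that add atoms: none
Why: Aluminium chloride-mediated acylation of an alkene (Friedel–Crafts type), in which the acylium ion adds to the CH2 terminus of 4, chloride capture gives 5 and loss of HCl on heating gives the conjugated β,β-dichlorovinyl ketone, a known sequence.

Step 3
Reactants: 6 4,4-dichlorobut-3-en-2-one
Product: 7 4,4-dimethoxybut-3-en-2-one
Conditions: NaOMe (2.2 equiv), MeOH, 0 °C → rt; distillation
Reagents that add atoms: sodium methoxide, [Na+].[O-]C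
Why: Two successive addition–elimination substitutions of methoxide at the β-carbon of the β,β-dichloro enone (nucleophilic vinylic substitution) give the ketene acetal, a known conversion.

Step 4
Reactants: 7 4,4-dimethoxybut-3-en-2-one
Product: 8 1,1-dimethoxy-3-(trimethylsilyloxy)buta-1,3-diene
Conditions: Me3SiCl, Et3N, ZnCl2 (cat.), toluene, rt → 40 °C; filtration, distillation
Reagents that add atoms: chlorotrimethylsilane, C[Si](C)(C)Cl
Why: Soft enolisation and O-silylation at the methyl group, the only enolisable site, gives the cross-conjugated 2-silyloxy diene, a known member of the 1,1-dialkoxy-3-silyloxy diene class.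

Step 5
Reactants: 9 3,4-dimethoxybenzyl chloride
Product: 10 diethyl (3,4-dimethoxybenzyl)phosphonate
Conditions: P(OEt)3, neat, 140 °C, EtCl distilled off
Reagents that add atoms: triethyl phosphite, CCOP(OCC)OCC
Why: Michaelis–Arbuzov reaction, in which the benzylic chloride alkylates phosphorus and chloride dealkylates the phosphonium ion, is the standard route to benzylphosphonates.

Step 6
Reactants: 8 1,1-dimethoxy-3-(trimethylsilyloxy)buta-1,3-diene (1.5 equiv); 2 3-methoxybut-3-en-2-one
Product: 12 (R)-4-acetyl-3,4-dimethoxycyclohex-2-en-1-one, via silyl enol ether cycloadduct 11 (not isolated)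
Conditions: [Cu(tBu-box)](OTf)2 (10 mol %, ligand antipode chosen for (R)-12), 3 Å MS, CH2Cl2, −78 °C; then 0.5 M HCl, THF, 0 °C
Reagents that add atoms: none
Why: Proposed new method: no α-alkoxy vinyl ketone has been used as the chelating partner of a chiral copper bis(oxazoline) Lewis acid, and the closest known reactions are the bis(oxazoline)–copper Diels–Alder and Mukaiyama–Michael reactions of two-point-binding acceptors (acryloyl imides, α-sulfenyl acrylates bound through C=O and the α-heteroatom) together with the thermal [4+2] reactions of 1,1-dialkoxy-3-silyloxy dienes. The divalent copper centre is expected to bind the ketone and α-methoxy oxygens of 2 in a five-membered chelate that activates the enone and fixes it s-trans; the CH2 terminus of 8, the nucleophilic end of the vinylogous ketene acetal, then adds to the enone CH2 (bond C2–C3), leaving a copper-bound α-methoxy enolate and a dimethoxy-stabilised allyl cation in one intermediate. The ring closes when the enolate carbon attacks the cationic acetal carbon (bond C4–C5), which is the second σ-bond of an asynchronous suprafacial [4+2] and, in the stepwise limit, a 6-(enolexo)-endo-trig Michael-type closure onto the O-silylated β,β-dimethoxy enone. The only new stereocentre, C4, is set in this closure by the ligand: the tert-butyl group beside the coordinated methoxy oxygen should screen one face of the chelated α-carbon so that C5 bonds to its Re face (OMe > acetyl > CH2), which gives the R ketone. The step needs regioselectivity, supplied by the matched polarity of the partners (nucleophilic diene CH2 to electrophilic enone CH2, acetal carbon to the α-carbon), and face selectivity, supplied by the rigid chelate; the silyl group stays on oxygen, so the catalyst is released without silyl transfer. Mild acid then hydrolyses the silyl enol ether of 11 and the resulting β-keto ketal loses methanol toward C6, the only direction open, to give the methoxy enone 12.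

Step 7
Reactants: 12 (R)-4-acetyl-3,4-dimethoxycyclohex-2-en-1-one; 10 diethyl (3,4-dimethoxybenzyl)phosphonate
Product: 14 (S)-4-[(E)-1-(3,4-dimethoxyphenyl)prop-1-en-2-yl]-3,4-dimethoxycyclohex-2-en-1-one, via lithiated phosphonate 13 (not isolated)
Conditions: 10 (1.5 equiv), n-BuLi, THF, −78 °C; then 12, −78 °C → rt
Reagents that add atoms: none
Why: Horner–Wadsworth–Emmons olefination, in which the aryl-stabilised phosphonate carbanion adds to the acetyl group, the only true ketone (the ring carbonyl is a far less electrophilic vinylogous ester), and the oxaphosphetane that places the aryl group trans to the bulky quaternary C4 collapses preferentially, as in the precedented E-selective olefination of α-alkoxy methyl ketones with (hetero)arylmethyl phosphonates; C4 carries no hydrogen and keeps its configuration (the descriptor changes from R to S only because the acetyl group is replaced by a lower-ranking alkenyl group).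

Step 8
Reactants: 14 (S)-4-[(E)-1-(3,4-dimethoxyphenyl)prop-1-en-2-yl]-3,4-dimethoxycyclohex-2-en-1-one
Product: 16 (4S)-4-[(E)-1-(3,4-dimethoxyphenyl)prop-1-en-2-yl]-6-hydroxy-3,4-dimethoxycyclohex-2-en-1-one (both C6 epimers), via potassium dienolate 15 (not isolated)
Conditions: KN(SiMe3)2, THF, −78 °C; then 2-(phenylsulfonyl)-3-phenyloxaziridine, −78 °C; AcOH quench
Reagents that add atoms: 2-(phenylsulfonyl)-3-phenyloxaziridine, O=S(=O)(c1ccccc1)N1OC1c1ccccc1
Why: Enolate hydroxylation with an N-sulfonyloxaziridine (Davis oxidation), in which the base removes a proton from the ring CH2 next to the carbonyl (C2 in the numbering of the plan), the only enolisable position because C4 is quaternary, and the enolate carbon attacks the oxaziridine oxygen; the new carbinol centre forms as a mixture that the next step erases.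

Step 9
Reactants: 16 (4S)-4-[(E)-1-(3,4-dimethoxyphenyl)prop-1-en-2-yl]-6-hydroxy-3,4-dimethoxycyclohex-2-en-1-one
Product: 17 (S)-4-[(E)-1-(3,4-dimethoxyphenyl)prop-1-en-2-yl]-2-hydroxy-4,5-dimethoxycyclohexa-2,5-dien-1-one
Conditions: Dess–Martin periodinane, pyridine, CH2Cl2, 0 °C → rt
Reagents that add atoms: none
Why: Dess–Martin oxidation of the acyloin gives the 1,2-dione, which can enolise only toward C3 and therefore tautomerises to the diosphenol, so the C2=C3 double bond of the target is installed regiospecifically with no elimination whose direction would have to be controlled.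

Step 10
Reactants: 17 (S)-4-[(E)-1-(3,4-dimethoxyphenyl)prop-1-en-2-yl]-2-hydroxy-4,5-dimethoxycyclohexa-2,5-dien-1-one
Product: 18 (S)-3-[(E)-1-(3,4-dimethoxyphenyl)prop-1-en-2-yl]-3,4-dimethoxy-6-oxocyclohexa-1,4-dien-1-yl trifluoromethanesulfonate
Conditions: PhNTf2, Et3N, DMAP (cat.), CH2Cl2, 0 °C → rt
Reagents that add atoms: N-phenylbis(trifluoromethanesulfonimide), O=S(=O)(N(c1ccccc1)S(=O)(=O)C(F)(F)F)C(F)(F)F
Why: O-sulfonylation of the acidic diosphenol hydroxyl with N-phenyltriflimide under amine base is a standard preparation of α-triflyloxy enones from 1,2-diones, and the mild reagent leaves the enol ether, the styrene and the tertiary allylic ether untouched.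

Step 11
Reactants: 18 (S)-3-[(E)-1-(3,4-dimethoxyphenyl)prop-1-en-2-yl]-3,4-dimethoxy-6-oxocyclohexa-1,4-dien-1-yl trifluoromethanesulfonate
Product: 19 (S)-2-allyl-4-[(E)-1-(3,4-dimethoxyphenyl)prop-1-en-2-yl]-4,5-dimethoxycyclohexa-2,5-dien-1-one (CNP0127782.2)
Conditions: allyl-SnBu3, Pd(PPh3)4 (5 mol %), LiCl, THF, 60 °C
Reagents that add atoms: allyltributylstannane, C=CC[Sn](CCCC)(CCCC)CCCC
Why: Stille cross-coupling, in which zerovalent palladium inserts into the vinyl C–O bond of the α-triflyloxy enone, LiCl assists transmetalation from the allylstannane and reductive elimination forms the C2–allyl bond at a carbon that is already sp2, so neither the ring double bonds nor the C4 stereocentre is touched.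

**Compound list**

1 | 3,3-dimethoxybutan-2-one | CC(=O)C(C)(OC)OC | starting material
2 | 3-methoxybut-3-en-2-one | C=C(OC)C(C)=O | intermediate
3 | acetyl chloride | CC(=O)Cl | starting material
4 | 1,1-dichloroethene | C=C(Cl)Cl | starting material
5 | 4,4,4-trichlorobutan-2-one | CC(=O)CC(Cl)(Cl)Cl | intermediate (not isolated)
6 | 4,4-dichlorobut-3-en-2-one | CC(=O)C=C(Cl)Cl | intermediate
7 | 4,4-dimethoxybut-3-en-2-one | CC(=O)C=C(OC)OC | intermediate
8 | 1,1-dimethoxy-3-(trimethylsilyloxy)buta-1,3-diene | C=C(O[Si](C)(C)C)C=C(OC)OC | intermediate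
9 | 3,4-dimethoxybenzyl chloride | COc1ccc(CCl)cc1OC | starting material
10 | diethyl (3,4-dimethoxybenzyl)phosphonate | CCOP(=O)(OCC)Cc1ccc(OC)c(OC)c1 | intermediate
11 | (S)-1-[1,2,2-trimethoxy-4-(trimethylsilyloxy)cyclohex-3-en-1-yl]ethan-1-one (silyl enol ether cycloadduct) | C[Si](C)(C)OC1=CC(OC)(OC)[C@@](OC)(C(C)=O)CC1 | intermediate (not isolated)
12 | (R)-4-acetyl-3,4-dimethoxycyclohex-2-en-1-one | O=C1CC[C@](OC)(C(C)=O)C(OC)=C1 | intermediate
13 | lithium (diethoxyphosphoryl)(3,4-dimethoxyphenyl)methanide (lithiated phosphonate) | [Li+].CCOP(=O)(OCC)[CH-]c1ccc(OC)c(OC)c1 | intermediate (not isolated)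
14 | (S)-4-[(E)-1-(3,4-dimethoxyphenyl)prop-1-en-2-yl]-3,4-dimethoxycyclohex-2-en-1-one | O=C1CC[C@](OC)(/C(C)=C/c2ccc(OC)c(OC)c2)C(OC)=C1 | intermediate
15 | potassium (S)-4-[(E)-1-(3,4-dimethoxyphenyl)prop-1-en-2-yl]-4,5-dimethoxycyclohexa-1,5-dien-1-olate (potassium dienolate) | [K+].[O-]C1=CC[C@](OC)(/C(C)=C/c2ccc(OC)c(OC)c2)C(OC)=C1 | intermediate (not isolated)
16 | (4S)-4-[(E)-1-(3,4-dimethoxyphenyl)prop-1-en-2-yl]-6-hydroxy-3,4-dimethoxycyclohex-2-en-1-one (both C6 epimers) | O=C1C(O)C[C@](OC)(/C(C)=C/c2ccc(OC)c(OC)c2)C(OC)=C1 | intermediate
17 | (S)-4-[(E)-1-(3,4-dimethoxyphenyl)prop-1-en-2-yl]-2-hydroxy-4,5-dimethoxycyclohexa-2,5-dien-1-one | O=C1C(O)=C[C@](OC)(/C(C)=C/c2ccc(OC)c(OC)c2)C(OC)=C1 | intermediate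
18 | (S)-3-[(E)-1-(3,4-dimethoxyphenyl)prop-1-en-2-yl]-3,4-dimethoxy-6-oxocyclohexa-1,4-dien-1-yl trifluoromethanesulfonate | O=C1C(OS(=O)(=O)C(F)(F)F)=C[C@](OC)(/C(C)=C/c2ccc(OC)c(OC)c2)C(OC)=C1 | intermediate
19 | (S)-2-allyl-4-[(E)-1-(3,4-dimethoxyphenyl)prop-1-en-2-yl]-4,5-dimethoxycyclohexa-2,5-dien-1-one | C=CCC1=C[C@](OC)(/C(C)=C/c2ccc(OC)c(OC)c2)C(OC)=CC1=O | target

**Step count**

Total step count: 11 steps. Longest linear sequence: 9 steps (steps 2, 3, 4, 6, 7, 8, 9, 10, 11), counted from acetyl chloride and 1,1-dichloroethene.

**Steps most likely to fail**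

Step 6 (the proposed method) is the riskiest. The copper chelate may discriminate the two faces of the α-carbon poorly, because the reacting carbon sits on the chelate ring and is screened only by the ligand arm next to the methoxy donor. The Michael-type intermediate may also lose its silyl group before it closes, which would leave an open-chain diketone, or the Lewis acid may decompose the ketene-acetal diene. The fallback uses known chemistry, sets out from 8 and 2, and returns at 12. The cycloaddition is run without catalyst (toluene, 80–100 °C, trace of hydroquinone), the normal thermal mode of 1,1-dialkoxy-3-silyloxy dienes with electron-poor alkenes, to give racemic 1-[1,2,2-trimethoxy-4-(trimethylsilyloxy)cyclohex-3-en-1-yl]ethan-1-one F1. The same dilute-acid treatment converts it into racemic 4-acetyl-3,4-dimethoxycyclohex-2-en-1-one F2. Preparative chromatography on a chiral stationary phase then separates 12, where the route is rejoined, from (S)-4-acetyl-3,4-dimethoxycyclohex-2-en-1-one F3, which is discarded.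

Step 7 is second. The basic carbanion may enolise the acetyl group without adding to it. The β-oxido adduct may also fragment with cleavage of the C4–acetyl bond (acyl transfer to the phosphonate), a path opened by the fact that the departing C4 carbanion is a vinylogous enolate. The E selectivity may be incomplete. The fallback sets out from 12 and 9 and returns at 14. Compound 9 is converted with Mg in THF at 0 °C into 3,4-dimethoxybenzylmagnesium chloride F4, which adds at −78 °C to the acetyl group; chelation by the α-methoxy group assists, and the magnesium alkoxide is not expected to fragment. This gives (4S)-4-[1-(3,4-dimethoxyphenyl)-2-hydroxypropan-2-yl]-3,4-dimethoxycyclohex-2-en-1-one F5 as a mixture of carbinol epimers. Syn-dehydration with the Burgess reagent (toluene, 60 °C) toward the benzylic hydrogens should then give the conjugated E alkene 14.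

Step 9 is third. Over-oxidation may cleave the C1–C2 bond of the acyloin, or the diosphenol may lose methanol from C4 toward an ortho-quinone if the medium turns acidic or strongly basic. The fallback sets out from 14 and returns at 19. Kinetic deprotonation with LiN(iPr)2 (THF, −78 °C) and alkylation with allyl bromide (α'-alkylation of a vinylogous ester) gives (4S)-6-allyl-4-[(E)-1-(3,4-dimethoxyphenyl)prop-1-en-2-yl]-3,4-dimethoxycyclohex-2-en-1-one F6. A second deprotonation with trapping by Me3SiCl gives (5S)-1-allyl-5-[(E)-1-(3,4-dimethoxyphenyl)prop-1-en-2-yl]-4,5-dimethoxy-2-(trimethylsilyloxy)cyclohexa-1,3-diene F7. Saegusa–Ito oxidation with palladium diacetate, Pd(OAc)2, in MeCN then dehydrogenates C2–C3 to give 19. This path is held in reserve because β-hydride loss toward the allylic CH2 of the side chain could compete with loss of the ring hydrogen.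

Further compounds
F1 | step 6 | racemic 1-[1,2,2-trimethoxy-4-(trimethylsilyloxy)cyclohex-3-en-1-yl]ethan-1-one | C[Si](C)(C)OC1=CC(OC)(OC)C(OC)(C(C)=O)CC1
F2 | step 6 | racemic 4-acetyl-3,4-dimethoxycyclohex-2-en-1-one | O=C1CCC(OC)(C(C)=O)C(OC)=C1
F3 | step 6 | (S)-4-acetyl-3,4-dimethoxycyclohex-2-en-1-one | O=C1CC[C@@](OC)(C(C)=O)C(OC)=C1
F4 | step 7 | 3,4-dimethoxybenzylmagnesium chloride | COc1ccc(C[Mg]Cl)cc1OC
F5 | step 7 | (4S)-4-[1-(3,4-dimethoxyphenyl)-2-hydroxypropan-2-yl]-3,4-dimethoxycyclohex-2-en-1-one (carbinol epimers) | O=C1CC[C@](OC)(C(C)(O)Cc2ccc(OC)c(OC)c2)C(OC)=C1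
F6 | step 9 | (4S)-6-allyl-4-[(E)-1-(3,4-dimethoxyphenyl)prop-1-en-2-yl]-3,4-dimethoxycyclohex-2-en-1-one (C6 epimers) | O=C1C(CC=C)C[C@](OC)(/C(C)=C/c2ccc(OC)c(OC)c2)C(OC)=C1
F7 | step 9 | (5S)-1-allyl-5-[(E)-1-(3,4-dimethoxyphenyl)prop-1-en-2-yl]-4,5-dimethoxy-2-(trimethylsilyloxy)cyclohexa-1,3-diene | C=CCC1=C(O[Si](C)(C)C)C=C(OC)[C@@](OC)(/C(C)=C/c2ccc(OC)c(OC)c2)C1
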